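## Analysis of the target

Target 16 is a halogenated bisabolane, C15H24BrClO2. It consists of a cyclohexane, ring A (C1–C6), with a tertiary alcohol at C1, a tertiary chloride and a methyl group at C4 and a secondary bromide at C5. Ring A is joined at C1 to the chain C7(=C14H2)–C8H2–C9H2–C10H(OH)–C11(CH3)=C12H2.

Ring A holds three stereocentres (1S,4R,5R in this numbering). Cl at C4 and Br at C5 are trans, the pattern of an anti addition across a former C4=C5 bond with chloride on the tertiary carbon. O1 and Cl4 are cis-1,4 and Br5 is cis-1,3 to C7, so one chair carries Br, Cl and the chain equatorial and OH and CH3 axial. C1 is stereogenic only through the remote C4/C5 substitution, so it cannot be set by face-selective addition to a symmetrical ketone. The fourth stereocentre, C10 (R), is an isolated secondary allylic carbinol five bonds from C1 and needs reagent control.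

Sensitive groups are the tertiary chloride with an antiperiplanar β-bromine (ionisation, reductive or base-induced elimination), the tertiary allylic alcohol C1–C7=C14 (acid-labile), and two 1,1-disubstituted alkenes that compete for electrophiles. The hard part is to add Br and Cl across C4=C5 with the right regiochemistry and on the right faces relative to C1, and to do so without touching the other π bonds. A conformationally controlled addition is expected to give the opposite facial result once the large C7 substituent is equatorial.

The route is built on one feature: O1 and Cl4 share a face of ring A and Br5 is anti to both. This is the topology of a transannular bromoether (O1 bridging C1 and C4, a 7-oxabicyclo[2.2.1]heptane) in which chlorine later replaces oxygen at C4 with retention.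

## Retrosynthetic reasoning

**C10–H (16 from 15).** The C10 carbinol is taken back to the isopropenyl ketone 15. C10 is too far from ring A for substrate control, and an enone with one α-branched sp2 substituent and one CH2 substituent is a good substrate for an oxazaborolidine-catalysed reduction. The forward step has to reduce only the C10 carbonyl and set (R).

**C7–C8 (15 from 10 and 13).** The bond between the 1,1-disubstituted alkene carbon C7 and C8 is cut, together with the C14–H bond. This leads to terminal alkyne 10 and racemic dienol 13. The forward reaction is a ruthenium-catalysed alkene–alkyne coupling of the redox-isomerising kind. It builds the exo-methylene unit, the C8–C9 link and the C10 carbonyl in one neutral, atom-economic step, without protecting groups and without organometallic reagents that would destroy the bromochloride. A cut at C1–C7 would instead need a basic vinylmetal and a β-bromo ketone.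

**C5–Br and C4–Cl (10 from 8, through 9).** Both halogens are removed to give ethynyl cyclohexenol 8, which has a single stereocentre. Forward, electrophilic bromine closes the O1–C4 bridge to bromoether 9, and a chlorotitanium Lewis acid reopens the bridge at C4 through the bromonium ion, so chlorine enters where oxygen left. The cut is made at the alkyne stage for three reasons: the alkyne is inert to the bromine electrophile, it does not stabilise a cation at C1, and no other alkene is present. After the chain is attached, C1–O would be allylic and would ionise first.

**C7≡C14 (8 from 6, through 7).** The alkyne is taken back to the aldehyde carbon of 6 by a one-carbon homologation. The acyl group on O1 is removed in the same flask through hydroxy aldehyde 7. C1 has no α-hydrogen and is not touched.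

**C1–C6 and C2–C3 (6 from 4 and 5).** Ring A is opened by a retro-Diels–Alder cut into isoprene 5 and 2-acyloxy enal 4. The forward cycloaddition forms the ring, places the methyl group para to C1 and creates C1 as the only stereocentre, under control of a chiral primary ammonium catalyst. This is the one place where absolute configuration is introduced for the ring.

**Building blocks (4 from 3, 3 from 1 and 2; 13 from 11 and 12).** Enal 4 comes from a thermal cycloreversion of dioxin 3, itself the enol ester of ketone 1 with acid chloride 2. Dienol 13 comes from 1,2-addition of Grignard reagent 12 to enal 11.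

## Alternatives that were turned down

**Alternative 1: the textbook cut at C1–C7.** The vinyllithium made from vinyl bromide A2 would add to the pre-halogenated ketone A1. It was turned down for three reasons:
- A1 is a β-bromo ketone. A basic organometallic would trigger enolisation and E1cB loss of bromide, or attack the vicinal dihalide reductively.
- The C1 configuration would rest only on the modest equatorial-attack preference of a cyclohexanone.
- A1 would need an enantioselective anti bromochlorination of an alkene with no directing handle, and A2 costs four to five steps with a protecting group.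

**Alternative 2: the biomimetic cut of C5–Br and C4–Cl at the very end.** The fully assembled triene diol A3 would be treated with an external bromonium source and chloride. It was turned down for three reasons:
- A3 has three alkenes, and the C10 hydroxyl can close in a 5-exo mode onto a bromonium ion at C7=C14.
- With the large C7 substituent equatorial, trans-diaxial Markovnikov opening puts bromine syn to the axial O1 and chlorine anti to it. That is the C4,C5-bis-epimer of 16.
- The oxygen tether cannot correct this at that stage, because C1–O is then allylic and would ionise in preference to C4–O.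

**Alternative 3: the chiral pool cut.** (−)-α-Bisabolol A4 already has all fifteen carbons and ring A. It would be dehydrated to the tetrasubstituted C1=C7 alkene A5, and oxygen would be brought back at C1 by epoxidation and isomerisation. It was turned down for three reasons:
- The oxygen must move from C7 to C1, and C1 passes through sp2. The only ring stereocentre of A4 is erased.
- The two faces of C1=C7 in A5 differ only in the position of the remote C4=C5 bond, so the centre cannot be rebuilt selectively.
- The prenyl and ring alkenes compete in every oxidation, and the problems of Alternative 2 remain afterwards.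

Key step: step 5

## Assumptions

- The (S)-diamine is written in step 3. If it gives the (1R) adduct, the (R)-diamine is used. The sense should be checked on 10, whose Br and Cl allow anomalous-dispersion crystallography.
- Dienol 13 is used as the racemate, because its carbinol centre becomes the C10 carbonyl in step 7.

## Route

Step 1
Reactants: 1 2,2-dimethyl-1,3-dioxan-5-one; 2 cyclohexanecarbonyl chloride
Product: 3 2,2-dimethyl-4H-1,3-dioxin-5-yl cyclohexanecarboxylate
Conditions: KN(SiMe3)2, THF, −78 °C; then 2, −78 → 0 °C
Reagents that add atoms: none
Why: Enolate O-acylation: the potassium enolate of 1 in THF should react with the hard acid chloride at oxygen to give the enol ester. No stereocentre is formed.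

Step 2
Reactants: 3 2,2-dimethyl-4H-1,3-dioxin-5-yl cyclohexanecarboxylate
Product: 4 3-oxoprop-1-en-2-yl cyclohexanecarboxylate (2-(cyclohexanecarbonyloxy)acrolein)
Conditions: toluene, 110 °C, BHT (cat.); used as a solution
Reagents that add atoms: none
Why: Thermal retro-hetero-Diels–Alder reaction of the 4H-1,3-dioxin. The O1–C2 and O3–C4 bonds break, acetone leaves and the 2-acyloxy enal is released.

Step 3
Reactants: 4 3-oxoprop-1-en-2-yl cyclohexanecarboxylate; 5 isoprene (2-methylbuta-1,3-diene)
Product: 6 (1S)-1-formyl-4-methylcyclohex-3-en-1-yl cyclohexanecarboxylate
Conditions: 5 (5 equiv), (S)-1,1'-binaphthyl-2,2'-diamine (10 mol%), HNTf2 (19 mol%), EtCN, −75 → −40 °C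
Reagents that add atoms: none
Why: Enantioselective Diels–Alder reaction through the iminium ion of the α-acyloxy enal with a chiral primary ammonium salt. The larger HOMO coefficient at C1 of isoprene bonds to the enal CH2, which gives the para (1,4) adduct. C1 is set by the catalyst, which shields one face of the iminium dienophile.

Step 4
Reactants: 6 (1S)-1-formyl-4-methylcyclohex-3-en-1-yl cyclohexanecarboxylate
Product: 8 (1S)-1-ethynyl-4-methylcyclohex-3-en-1-ol, via hydroxy aldehyde 7 (not isolated)
Conditions: K2CO3, MeOH, 0 °C → rt; then dimethyl (1-diazo-2-oxopropyl)phosphonate, rt
Reagents that add atoms: dimethyl (1-diazo-2-oxopropyl)phosphonate, COP(=O)(OC)C(=[N+]=[N-])C(C)=O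
Why: Methanolysis, helped by the neighbouring hemiacetal alkoxide, should remove the acyl group to give 7. Ohira–Bestmann homologation then converts the aldehyde into the terminal alkyne (olefination by the diazophosphonate, loss of N2, 1,2-hydrogen shift of the alkylidene carbene). C1 has no α-hydrogen and none of its bonds is broken, so the configuration from step 3 is kept.

Step 5
Reactants: 8 (1S)-1-ethynyl-4-methylcyclohex-3-en-1-ol
Product: 10 (1S,3R,4R)-3-bromo-4-chloro-1-ethynyl-4-methylcyclohexan-1-ol, via bromoether 9 (not isolated)
Conditions: NBS (1.05 equiv), CH2Cl2, 0 °C, dark; then TiCl4 (2.5 equiv), −78 → −30 °C; aq. NaHCO3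
Reagents that add atoms: N-bromosuccinimide, O=C1CCC(=O)N1Br; titanium tetrachloride, Cl[Ti](Cl)(Cl)Cl
Why: Proposed new method: electrophilic bromine adds reversibly to both faces of C4=C5 of 8, but only the bromonium ion anti to the C1 hydroxyl can be captured, across the ring through the boat, by O1 at the tertiary carbon C4 (5-exo closure), which gives the 7-oxabicyclo[2.2.1]heptane 9 with bromine endo; the closest known reaction type for this half is the bromoetherification of cyclohex-3-en-1-ols. TiCl4 then binds the bridging oxygen and the strained C4–O bond ionises with anchimeric assistance from the antiperiplanar bromine, so the bromonium ion is regenerated by the microscopic reverse of its capture; the closest known reaction types are the cleavage of ethers by chlorotitanium or chloroboron Lewis acids and the substitution of anti β-bromo alcohols by halide with retention through a bromonium ion. Chloride from the titanium-bound alkoxide opens the bromonium ion at C4 on the face the oxygen has just left, so C4 is substituted with net retention (two inversions). C5 is therefore fixed by the tether (Br anti to O1) and C4 by the bromine bridge (Cl anti to Br, hence cis to O1); both are relayed from C1 alone. Three selectivities are needed: alkene over alkyne, secured because an alkyne is far less nucleophilic towards bromine; C4–O over C1–O heterolysis, secured because C1 would give a tertiary propargylic cation that is inductively destabilised and has no participating neighbour, whereas C4 is pushed by bromine; and chloride capture over proton loss, secured by the tight ion pair with a chloride-rich titanate at low temperature. Strain release of the oxanorbornane and the strong O–Ti bond should make the opening irreversible.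

Step 6
Reactants: 11 methacrolein (2-methylprop-2-enal); 12 vinylmagnesium bromide
Product: 13 2-methylpenta-1,4-dien-3-ol (racemic)
Conditions: THF, −78 → 0 °C; aq. NH4Cl
Reagents that add atoms: none
Why: 1,2-Addition of a Grignard reagent to the enal carbonyl at low temperature. The racemate is sufficient, since this centre is oxidised in step 7.

Step 7
Reactants: 10 (1S,3R,4R)-3-bromo-4-chloro-1-ethynyl-4-methylcyclohexan-1-ol; 13 2-methylpenta-1,4-dien-3-ol
Product: 15 6-[(1S,3R,4R)-3-bromo-4-chloro-1-hydroxy-4-methylcyclohexyl]-2-methylhepta-1,6-dien-3-one, via dienol 14 (not isolated)
Conditions: CpRu(MeCN)3PF6 (10 mol%), 13 (2 equiv), acetone, rt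
Reagents that add atoms: none
Why: Ruthenium-catalysed alkene–alkyne coupling (Alder-ene type, redox-isomerising variant with allylic alcohols). Oxidative cyclisation forms a ruthenacyclopentene with the new C–C bond at the internal alkyne carbon C7, since the propargylic hydroxyl can chelate ruthenium only in this orientation; β-hydride elimination of the carbinol hydrogen and reductive elimination give dienol 14, which tautomerises to 15. The conditions are neutral and at room temperature, so the bromochloride and the tertiary alcohol should survive, and the 1,1-disubstituted alkene of 13 cannot enter the metallacycle.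

Step 8
Reactants: 15 6-[(1S,3R,4R)-3-bromo-4-chloro-1-hydroxy-4-methylcyclohexyl]-2-methylhepta-1,6-dien-3-one
Product: 16 (1S,3R,4R)-3-bromo-4-chloro-1-[(5R)-5-hydroxy-6-methylhepta-1,6-dien-2-yl]-4-methylcyclohexan-1-ol
Conditions: (S)-2-methyl-CBS-oxazaborolidine (20 mol%), catecholborane (2.5 equiv), toluene, −78 °C; MeOH, then pH 7 buffer
Reagents that add atoms: none
Why: Corey–Bakshi–Shibata reduction. The ketone binds the ring boron with the α-branched isopropenyl group as the large substituent and the C9 methylene as the small one; by analogy with aryl methyl ketones the (S)-catalyst should give the (R)-carbinol at C10. Catecholborane at −78 °C should leave the isolated alkenes and the halides untouched.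

## Compound list

1 | 2,2-dimethyl-1,3-dioxan-5-one | CC1(C)OCC(=O)CO1 | starting material
2 | cyclohexanecarbonyl chloride | O=C(Cl)C1CCCCC1 | starting material
3 | 2,2-dimethyl-4H-1,3-dioxin-5-yl cyclohexanecarboxylate | CC1(C)OCC(OC(=O)C2CCCCC2)=CO1 | intermediate
4 | 3-oxoprop-1-en-2-yl cyclohexanecarboxylate | C=C(C=O)OC(=O)C1CCCCC1 | intermediate
5 | isoprene (2-methylbuta-1,3-diene) | C=CC(C)=C | starting material
6 | (1S)-1-formyl-4-methylcyclohex-3-en-1-yl cyclohexanecarboxylate | O=C[C@]1(OC(=O)C2CCCCC2)CCC(C)=CC1 | intermediate
7 | (1S)-1-hydroxy-4-methylcyclohex-3-ene-1-carbaldehyde | O=C[C@]1(O)CCC(C)=CC1 | intermediate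
8 | (1S)-1-ethynyl-4-methylcyclohex-3-en-1-ol | C#C[C@]1(O)CCC(C)=CC1 | intermediate
9 | (1R,2R,4S)-2-bromo-4-ethynyl-1-methyl-7-oxabicyclo[2.2.1]heptane (bromine endo, anti to the oxygen bridge) | C#C[C@@]12CC[C@@](C)(O1)[C@H](Br)C2 | intermediate
10 | (1S,3R,4R)-3-bromo-4-chloro-1-ethynyl-4-methylcyclohexan-1-ol | C#C[C@]1(O)CC[C@@](C)(Cl)[C@H](Br)C1 | intermediate
11 | methacrolein (2-methylprop-2-enal) | C=C(C)C=O | starting material
12 | vinylmagnesium bromide | C=C[Mg]Br | starting material
13 | 2-methylpenta-1,4-dien-3-ol (racemic) | C=CC(O)C(C)=C | intermediate
14 | (3Z)-6-[(1S,3R,4R)-3-bromo-4-chloro-1-hydroxy-4-methylcyclohexyl]-2-methylhepta-1,3,6-trien-3-ol | C=C(C)/C(O)=C/CC(=C)[C@]1(O)CC[C@@](C)(Cl)[C@H](Br)C1 | intermediate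
15 | 6-[(1S,3R,4R)-3-bromo-4-chloro-1-hydroxy-4-methylcyclohexyl]-2-methylhepta-1,6-dien-3-one | C=C(C)C(=O)CCC(=C)[C@]1(O)CC[C@@](C)(Cl)[C@H](Br)C1 | intermediate
16 | (1S,3R,4R)-3-bromo-4-chloro-1-[(5R)-5-hydroxy-6-methylhepta-1,6-dien-2-yl]-4-methylcyclohexan-1-ol | C=C(C)[C@H](O)CCC(=C)[C@]1(O)CC[C@@](C)(Cl)[C@H](Br)C1 | target

## Step count and least certain steps

Total step count: 8. Longest linear sequence: 7 steps (1, 2, 3, 4, 5, 7, 8); step 6 is a one-step side branch.

**Step 5 (key step, proposed new method).** The most likely failures are heterolysis of the wrong C–O bond of the titanium-bound ether (C1–O instead of C4–O), proton loss from the regenerated bromonium ion instead of chloride capture, or a slow transannular closure that lets unselective bromination compete. The fallback uses known chemistry and replaces the tether by conformational control. It sets out from 8. Silylation (Et3SiOTf, 2,6-lutidine, CH2Cl2, −78 °C) gives triethylsilyl ether F1. Anti addition of bromine chloride from Bu4N+ BrCl2− (CH2Cl2, −78 °C) is Markovnikov and trans-diaxial. The half-chair with the slim ethynyl group pseudoaxial and the silyloxy group pseudoequatorial places bromine syn to ethynyl and chlorine syn to oxygen, so bromochloride F2 should be the major diastereomer. HF·pyridine in THF at 0 °C removes the silyl group, and the route is rejoined at 10.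

**Step 7.** The most likely failures are sequestration of the ruthenium catalyst by the skipped dienol, redox isomerisation of 13 without coupling, and erosion of the branched regiocontrol in the metallacycle. The fallback sets out from 10 and forms C10–C11 separately. The same kind of coupling is run with allyl alcohol, the simplest partner for propargylic alcohols (Cp*RuCl(cod), rt), and gives hydroxy aldehyde F3 (in equilibrium with its lactol). Isopropenylmagnesium bromide (excess, THF, −78 °C) gives 16 together with its C10 epimer F4. MnO2 in CH2Cl2 oxidises the secondary allylic alcohol of the mixture, and the route is rejoined at 15.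

**Step 3.** The most likely failure is weak enantioface discrimination with a small acyclic diene, or an inverted sense of induction. The fallback is a resolution. It sets out from 8 of insufficient enantiomeric purity. NaH and (1R)-1-phenylethyl isocyanate in THF give diastereomeric carbamates, and carbamate F5 is separated by crystallisation or chromatography. HSiCl3 and Et3N cleave it, and the route is rejoined at 8.

**Step 4.** The most likely failure is acyl migration onto the hemiacetal or betaine oxygen, which stalls the olefination, or incomplete ester cleavage. The fallback removes the acyl group reductively. It sets out from 6. LiAlH4 in THF at 0 °C gives diol F6. Selective oxidation of the primary alcohol (TEMPO, PhI(OAc)2, CH2Cl2) gives 7, now isolated. The Ohira–Bestmann reaction on 7 rejoins the route at 8.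

**Step 8.** The most likely failure is poor facial selectivity if the isopropenyl and methylene substituents are not differentiated enough, with 1,4-reduction as a side process. The fallback is reduction followed by kinetic resolution. It sets out from 15. Luche reduction (NaBH4, CeCl3·7H2O, MeOH, −78 °C) gives 16 together with its C10 epimer F4. A Sharpless kinetic resolution (Ti(OiPr)4, L-(+)-diisopropyl tartrate, t-BuOOH, 4 Å sieves, CH2Cl2, −20 °C) should epoxidise the (5S) epimer faster, to epoxy alcohol F7, and leave 16, where the route is rejoined.

## Further compounds

F1 | step 5 | triethyl{[(1S)-1-ethynyl-4-methylcyclohex-3-en-1-yl]oxy}silane | C#C[C@]1(O[Si](CC)(CC)CC)CCC(C)=CC1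
F2 | step 5 | {[(1S,3R,4R)-3-bromo-4-chloro-1-ethynyl-4-methylcyclohexyl]oxy}triethylsilane | C#C[C@]1(O[Si](CC)(CC)CC)CC[C@@](C)(Cl)[C@H](Br)C1
F3 | step 7 | 4-[(1S,3R,4R)-3-bromo-4-chloro-1-hydroxy-4-methylcyclohexyl]pent-4-enal | O=CCCC(=C)[C@]1(O)CC[C@@](C)(Cl)[C@H](Br)C1
F4 | step 7 | (1S,3R,4R)-3-bromo-4-chloro-1-[(5S)-5-hydroxy-6-methylhepta-1,6-dien-2-yl]-4-methylcyclohexan-1-ol | C=C(C)[C@@H](O)CCC(=C)[C@]1(O)CC[C@@](C)(Cl)[C@H](Br)C1
F5 | step 3 | (1S)-1-ethynyl-4-methylcyclohex-3-en-1-yl N-[(1R)-1-phenylethyl]carbamate | C[C@@H](NC(=O)O[C@@]1(C#C)CCC(C)=CC1)c1ccccc1
F6 | step 4 | (1S)-1-(hydroxymethyl)-4-methylcyclohex-3-en-1-ol | OC[C@]1(O)CCC(C)=CC1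
F7 | step 8 | (1S,3R,4R)-3-bromo-4-chloro-1-{(5S)-5-hydroxy-5-[(2R)-2-methyloxiran-2-yl]pent-1-en-2-yl}-4-methylcyclohexan-1-ol | C[C@@]1(CO1)[C@@H](O)CCC(=C)[C@]2(O)CC[C@@](C)(Cl)[C@H](Br)C2
A1 | alternative 1 | (3R,4R)-3-bromo-4-chloro-4-methylcyclohexan-1-one | O=C1CC[C@@](C)(Cl)[C@H](Br)C1
A2 | alternative 1 | tert-butyl{[(3R)-6-bromo-2-methylhepta-1,6-dien-3-yl]oxy}dimethylsilane | C=C(C)[C@H](O[Si](C)(C)C(C)(C)C)CCC(Br)=C
A3 | alternative 2 | (1S)-1-[(5R)-5-hydroxy-6-methylhepta-1,6-dien-2-yl]-4-methylcyclohex-3-en-1-ol | C=C(C)[C@H](O)CCC(=C)[C@]1(O)CCC(C)=CC1
A4 | alternative 3 | (−)-α-bisabolol, (2S)-6-methyl-2-[(1S)-4-methylcyclohex-3-en-1-yl]hept-5-en-2-ol | CC1=CC[C@H](CC1)[C@@](C)(O)CCC=C(C)C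
A5 | alternative 3 | (E)-γ-bisabolene, (4E)-1-methyl-4-(6-methylhept-5-en-2-ylidene)cyclohex-1-ene (formed with its Z isomer) | CC1=CC/C(CC1)=C(\C)CCC=C(C)C
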